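**Retrosynthetic overview**

1. The target is three ready-made phloroglucinol rings joined by two CH2 bridges; no ring is built. The outer rings are regioisomers: in ring A the methoxy group is para to the butanoyl group, in ring C it is para to the bridge carbon. The trimer is therefore unsymmetrical.
2. Key disconnection: the two aryl O–CH3 bonds. If the bridge carbon of ring C is carried as an aldehyde, each methoxy oxygen sits para to a carbonyl carbon, so one proton-gated, para-selective O-methylation sets both.
3. Ring A: 2-methylphloroglucinol → C-butanoylation → O-methylation. Ring C: 2-methylphloroglucinol → C-formylation → O-methylation → C-butanoylation at the last free position.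
4. Bridges last: ring A Mannich base + phloroacetophenone (ring B); then ring C aldehyde → benzylic amine (C–N) → quinone methide → ring B.

Assumption: the target has no stereocentre, so there is no enantiomer to select; the route makes the one achiral compound drawn.

**Route**

Step 1
Reactants: 1 2-methylphloroglucinol
Product: 2 1-(2,4,6-trihydroxy-3-methylphenyl)butan-1-one
Conditions: PrCOCl (1.1 equiv), AlCl3 (3.5 equiv), PhNO2, 0 → 50 °C; ice–HCl
Reagents that add atoms: butanoyl chloride, CCCC(=O)Cl
Why: Friedel–Crafts acylation; the two free ring positions of 1 are equivalent, so only one mono-ketone can form, and its AlCl3 complex is too deactivated for a second acylation.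

Step 2
Reactants: 2 1-(2,4,6-trihydroxy-3-methylphenyl)butan-1-one
Product: 3 1-(2,6-dihydroxy-4-methoxy-3-methylphenyl)butan-1-one (aspidinol)
Conditions: O-methyl-N,N'-diisopropylisourea (1.0 equiv), THF, 45 °C; filter off the urea
Reagents that add atoms: O-methyl-N,N'-diisopropylisourea, COC(=NC(C)C)NC(C)C
Why: Proposed new method: proton-gated O-methylation by an O-alkylisourea, in which the OH para to the ketone (a vinylogous carboxylic acid, pKa about 8, whose anion is held by both ortho OH groups hydrogen-bonding to the carbonyl oxygen) is the first to protonate the one equivalent of isourea, and the isouronium/phenoxide ion pair collapses by SN2 at the O-methyl group to give the para ether and neutral diisopropylurea, with no free base present to drive C-methylation or a second methylation; closest known reaction type: methyl ester formation from carboxylic acids with O-alkylisoureas, and the para-selective diazomethane methylation of chelated polyhydroxyaryl ketones.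

Step 3
Reactants: 1 2-methylphloroglucinol
Product: 5 2,4,6-trihydroxy-3-methylbenzaldehyde, via Vilsmeier iminium chloride 4 (not isolated)
Conditions: POCl3 (1.1 equiv), DMF (1.2 equiv), EtOAc, 0 → 25 °C; then H2O, 70 °C
Reagents that add atoms: N,N-dimethylformamide, CN(C)C=O; water, O
Why: Vilsmeier–Haack formylation; the two free positions of 1 are equivalent and the iminium salt 4 deactivates the ring against a second formylation.

Step 4
Reactants: 5 2,4,6-trihydroxy-3-methylbenzaldehyde
Product: 6 2,6-dihydroxy-4-methoxy-3-methylbenzaldehyde
Conditions: O-methyl-N,N'-diisopropylisourea (1.0 equiv), THF, 40 °C; filter off the urea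
Reagents that add atoms: O-methyl-N,N'-diisopropylisourea, COC(=NC(C)C)NC(C)C
Why: Proposed new method: the same proton-gated isourea O-methylation as in step 2, here on a vinylogous formic acid, where the OH para to the formyl group (pKa about 7) protonates the isourea and is methylated within the ion pair while the two formyl-chelated ortho OH groups stay free, which places the methoxy group para to the carbon that later becomes the methylene bridge of ring C; closest known reaction type: O-alkylisourea esterification of carboxylic acids and para-selective diazomethane methylation of chelated polyhydroxybenzaldehydes.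

Step 5
Reactants: 6 2,6-dihydroxy-4-methoxy-3-methylbenzaldehyde
Product: 7 3-butanoyl-2,6-dihydroxy-4-methoxy-5-methylbenzaldehyde
Conditions: (PrCO)2O (1.3 equiv), MeSO3H, 45 °C; ice–water
Reagents that add atoms: butanoic anhydride, CCCC(=O)OC(=O)CCC
Why: Friedel–Crafts acylation (with Fries-type O-to-C transfer in MeSO3H) at the only free ring position, the same second C-acylation that converts monoacylphloroglucinols into 2,4-diacylphloroglucinols, so the butanoyl group can only land between the methoxy and hydroxy groups.

Step 6
Reactants: 3 aspidinol; 8 phloroacetophenone (3 equiv)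
Product: 11 1-{3-[(3-acetyl-2,4,6-trihydroxyphenyl)methyl]-2,6-dihydroxy-4-methoxy-5-methylphenyl}butan-1-one, via ring A Mannich base 9 (not isolated), via ring A ortho-quinone methide 10 (not isolated)
Conditions: Me2NCH2NMe2 (1.05 equiv), dioxane, 60 °C; evaporate; then 8 (3.0 equiv), dioxane–AcOH (10:1), 70 °C
Reagents that add atoms: bis(dimethylamino)methane, CN(C)CN(C)C
Why: Phenolic Mannich reaction at the only free ring carbon of 3, then thermal loss of dimethylamine to ortho-quinone methide 10 and its C-alkylation of 8 (Friedel–Crafts-type conjugate addition); the electrophile exists only on ring A, and the excess of 8 holds the reaction at the mono-adduct.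

Step 7
Reactants: 7 ring C aldehyde (1.2 equiv); 11 ring A–CH2–ring B dimer
Product: 15 CNP0184345.0, via iminium zwitterion 12 (not isolated), via ring C Mannich base 13 (not isolated), via ring C ortho-quinone methide 14 (not isolated)
Conditions: Me2NH (2 M in THF, 1.5 equiv), NaBH(OAc)3 (1.5 equiv), AcOH (1 equiv), ClCH2CH2Cl, 25 °C; H2O wash, evaporate; then 11 (0.85 equiv), dioxane–AcOH (10:1), 70 °C
Reagents that add atoms: none
Why: Reductive amination (C–N bond formation) turns the formyl carbon of 7 into the benzylic amine 13, a phenolic Mannich base that on warming loses dimethylamine to ortho-quinone methide 14, which is trapped at the single free ring carbon of 11 (Friedel–Crafts-type conjugate addition), so the second bridge can only form between ring C and ring B; no stereocentre is created.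

**Compound list**

1 | 2-methylbenzene-1,3,5-triol (2-methylphloroglucinol) | Cc1c(O)cc(O)cc1O | starting material
2 | 1-(2,4,6-trihydroxy-3-methylphenyl)butan-1-one | CCCC(=O)c1c(O)cc(O)c(C)c1O | intermediate
3 | 1-(2,6-dihydroxy-4-methoxy-3-methylphenyl)butan-1-one (aspidinol, ring A monomer) | CCCC(=O)c1c(O)cc(OC)c(C)c1O | intermediate
4 | N-methyl-N-[(2,4,6-trihydroxy-3-methylphenyl)methylidene]methanaminium chloride (Vilsmeier iminium chloride, not isolated) | C[N+](C)=Cc1c(O)cc(O)c(C)c1O.[Cl-] | intermediate
5 | 2,4,6-trihydroxy-3-methylbenzaldehyde | O=Cc1c(O)cc(O)c(C)c1O | intermediate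
6 | 2,6-dihydroxy-4-methoxy-3-methylbenzaldehyde | O=Cc1c(O)cc(OC)c(C)c1O | intermediate
7 | 3-butanoyl-2,6-dihydroxy-4-methoxy-5-methylbenzaldehyde (ring C aldehyde) | O=Cc1c(O)c(C(=O)CCC)c(OC)c(C)c1O | intermediate
8 | 1-(2,4,6-trihydroxyphenyl)ethan-1-one (phloroacetophenone, ring B) | CC(=O)c1c(O)cc(O)cc1O | starting material
9 | 1-{3-[(dimethylamino)methyl]-2,6-dihydroxy-4-methoxy-5-methylphenyl}butan-1-one (ring A Mannich base, not isolated) | CCCC(=O)c1c(O)c(C)c(OC)c(CN(C)C)c1O | intermediate
10 | 2-butanoyl-3-hydroxy-5-methoxy-4-methyl-6-methylidenecyclohexa-2,4-dien-1-one (ring A ortho-quinone methide, not isolated) | C=C1C(=O)C(C(=O)CCC)=C(O)C(C)=C1OC | intermediate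
11 | 1-{3-[(3-acetyl-2,4,6-trihydroxyphenyl)methyl]-2,6-dihydroxy-4-methoxy-5-methylphenyl}butan-1-one (ring A–CH2–ring B dimer) | CCCC(=O)c1c(O)c(C)c(OC)c(Cc2c(O)cc(O)c(C(C)=O)c2O)c1O | intermediate
12 | 2-butanoyl-6-[(dimethyliminio)methyl]-5-hydroxy-3-methoxy-4-methylphenolate (iminium zwitterion, not isolated) | C[N+](C)=Cc1c([O-])c(C(=O)CCC)c(OC)c(C)c1O | intermediate
13 | 1-{3-[(dimethylamino)methyl]-2,4-dihydroxy-6-methoxy-5-methylphenyl}butan-1-one (ring C Mannich base, not isolated) | CN(C)Cc1c(O)c(C(=O)CCC)c(OC)c(C)c1O | intermediate
14 | 4-butanoyl-3-hydroxy-5-methoxy-6-methyl-2-methylidenecyclohexa-3,5-dien-1-one (ring C ortho-quinone methide, not isolated) | C=C1C(=O)C(C)=C(OC)C(C(=O)CCC)=C1O | intermediate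
15 | 1-[3-({3-acetyl-5-[(3-butanoyl-2,4-dihydroxy-6-methoxy-5-methylphenyl)methyl]-2,4,6-trihydroxyphenyl}methyl)-2,4-dihydroxy-6-methoxy-5-methylphenyl]butan-1-one (CNP0184345.0, achiral) | CCCC(=O)c1c(O)c(C)c(OC)c(Cc2c(O)c(Cc3c(O)c(C)c(OC)c(C(=O)CCC)c3O)c(O)c(C(C)=O)c2O)c1O | target

**Step count and risks**

Total steps: 7. Longest linear sequence: 4 (steps 3, 4, 5, 7 from 1; equally steps 1, 2, 6, 7).

Steps most likely to fail:

- **Step 2 (new O-methylation, ketone).** The risk is incomplete site or mono-selectivity: product 3 is only about one pKa unit less acidic than 2. The fallback uses known chemistry and moves the selectivity from ether formation to ether cleavage. It sets out from 2 and returns at 3. Exhaustive O-methylation of 2 (Me2SO4, K2CO3, acetone, reflux) gives 1-(2,4,6-trimethoxy-3-methylphenyl)butan-1-one F1. AlCl3 in chlorobenzene at 80 °C, anchored on the ketone oxygen, then cleaves only the two methyl ethers ortho to the carbonyl and leaves the para methoxy group, giving 3.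

- **Step 4 (new O-methylation, aldehyde).** The risks are the same, plus possible attack of the isourea nitrogen on the formyl group. The fallback is again known chemistry; it sets out from 5 and returns at 6. Exhaustive O-methylation of 5 (Me2SO4, K2CO3, acetone, reflux) gives 2,4,6-trimethoxy-3-methylbenzaldehyde F2. Chelation-controlled cleavage with AlCl3 (CH2Cl2, reflux) removes the two methyl groups ortho to the formyl group and gives 6.

- **Step 7 (one-flask reductive amination and hetero-coupling).** The risks are slow reduction of the stabilised iminium 12, reduction of quinone methide 14 to a C-methyl group by leftover hydride, and acid-induced scrambling of the bridge already present. The fallback drops the amine and uses the aldehyde itself as the electrophile; it sets out from 7 and 11 and returns at 15. CF3CO2H in CH2Cl2 at 0 °C condenses 7 with the free ring carbon of 11 to the racemic diarylcarbinol (15 with the ring B–ring C bridge as CH(OH)) F3. Et3SiH is added only after condensation is complete and reduces the carbinol, through its stabilised diarylmethyl cation, to 15 (ionic hydrogenation).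

**Further compounds**

F1 | step 2 | 1-(2,4,6-trimethoxy-3-methylphenyl)butan-1-one | CCCC(=O)c1c(OC)cc(OC)c(C)c1OC
F2 | step 4 | 2,4,6-trimethoxy-3-methylbenzaldehyde | O=Cc1c(OC)cc(OC)c(C)c1OC
F3 | step 7 | racemic diarylcarbinol, 15 with CH(OH) in place of the ring B–ring C CH2 | CCCC(=O)c1c(O)c(C)c(OC)c(Cc2c(O)c(C(O)c3c(O)c(C)c(OC)c(C(=O)CCC)c3O)c(O)c(C(C)=O)c2O)c1O
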